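**Strategy.** Both sulfate esters are disconnected to S(VI)–F chemistry on unprotected luteolin. In one operation sulfuryl fluoride ties the ortho oxygens O3' and O4' of ring B into a five-membered cyclic sulfate and converts O7 of ring A into a fluorosulfate, while the 5-OH, chelated to the C4 carbonyl, stays free. The feature exploited is that O4' is para to the C1'–C2 bond and conjugated with the C2=C3–C4=O unit of ring C, hence more acidic than O3': hydrolytic opening of the cyclic sulfate should expel O4' and keep sulfur on O3'. The precursor is luteolin itself, assembled in two steps from phloroacetophenone and veratroyl chloride.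

Key step: step 3

Remark: the target has no stereocentre, so no enantiomer has to be secured; the aryl sulfate monoesters 9 and 11 would be handled as sodium salts (11 passed through a cold H+ resin where the free acid is wanted) and are written as neutral acids.

**Step 1**
Reactants: 1 2,4,6-trihydroxyacetophenone; 2 3,4-dimethoxybenzoyl chloride
Product: 3 1-(3,4-dimethoxyphenyl)-3-(2,4,6-trihydroxyphenyl)propane-1,3-dione
Conditions: LiHMDS (5 equiv), THF, −78 → −10 °C; then 2 (1.0 equiv), −78 °C → rt; aq. HCl
Reagents that add atoms: none
Why: The tetralithiated acetophenone (three phenoxides plus the ketone enolate) should be aroylated at the enolate carbon, the fifth equivalent of base absorbing the acidic diketone proton (Claisen-type C-aroylation of a ketone polyanion; any O-aroylated material converges by Baker–Venkataraman acyl shift in the same medium).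

**Step 2**
Reactants: 3 1-(3,4-dimethoxyphenyl)-3-(2,4,6-trihydroxyphenyl)propane-1,3-dione
Product: 5 luteolin, via 5,7-dihydroxy-3',4'-dimethoxyflavone 4 (not isolated)
Conditions: pyridine·HCl (20 equiv), neat melt, 185 °C, N2; then H2O, filter, recrystallise (aq. EtOH)
Reagents that add atoms: none
Why: Acid-catalysed cyclodehydration of the o-hydroxyaryl β-diketone (second stage of a Baker–Venkataraman flavone synthesis) should give flavone 4, whose two aryl methyl ethers are then cleaved by chloride at methyl in the pyridinium melt (pyridinium chloride O-demethylation); ring A is a symmetrical phloroglucinol, so a Wessely–Moser reopening cannot alter the constitution.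

**Step 3**
Reactants: 5 luteolin; 6 sulfuryl fluoride
Product: 8 luteolin 3',4'-cyclic sulfate 7-fluorosulfate, via luteolin 7,4'-bis(fluorosulfate) 7 (not isolated)
Conditions: SO2F2 (2.2 equiv, metered as a titrated MeCN solution), iPr2NEt (4 equiv), MeCN/THF, 0 °C → rt; cold dilute HCl wash, short silica plug
Reagents that add atoms: sulfuryl fluoride (compound 6), O=S(=O)(F)F
Why: Each reacting phenoxide attacks S(VI) of SO2F2 with loss of fluoride (SuFEx); O7 and O4', the two most acidic hydroxyls, should give bis(fluorosulfate) 7, and the neighbouring O3' phenoxide then displaces the remaining fluoride on the ring-B sulfur. The closest known reactions are the fluorosulfation of phenols with SO2F2 and a tertiary amine and the conversion of catechol into its cyclic sulfate under the same conditions. The one new ring, a five-membered 1,3,2-dioxathiole 2,2-dioxide fused to ring B, closes by intramolecular substitution at sulfur in a 5-exo mode with fluoride leaving outside the ring. No stereocentre is formed. The step needs chemoselectivity among four hydroxyls: the 5-OH is hydrogen-bonded to the C4 carbonyl and is the least acidic and least nucleophilic, so about two equivalents of SO2F2 with a hindered trialkylamine at 0 °C should leave it free, while the ortho relationship of O3' and O4' should make ring closure faster than a second intermolecular fluorosulfation on ring B.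

**Step 4**
Reactants: 8 luteolin 3',4'-cyclic sulfate 7-fluorosulfate
Product: 9 luteolin 3'-sulfate 7-fluorosulfate
Conditions: aq. NaHCO3 (pH ≈ 8.5), MeCN, 0 °C → rt; C18 desalting (Na salt)
Reagents that add atoms: water, O
Why: Proposed new method: hydroxide or water should attack the strained S(VI) of the five-membered diaryl sulfate in line with the ring oxygen that is the better leaving group, and O4', whose phenoxide is delocalised through ring B into the C2=C3–C4=O unit, should depart in preference to O3', leaving the sulfate monoester on O3'; the closest known reaction type is the alkaline hydrolysis of catechol cyclic sulfate, which proceeds by S–O fission far faster than that of acyclic diaryl sulfates, and the aryl fluorosulfate on O7 should be inert at this pH.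

**Step 5**
Reactants: 9 luteolin 3'-sulfate 7-fluorosulfate
Product: 11 luteolin 7,3'-disulfate, via 2-hydroxyethyl sulfate diester 10 (not isolated)
Conditions: Cs2CO3 (5 equiv), ethylene glycol, rt; AcOH to pH 7, C18 then Sephadex LH-20, Na+ exchange
Reagents that add atoms: ethylene glycol, OCCO
Why: Glycolate should displace fluoride at S(VI) (SuFEx) and the resulting 2-hydroxyethyl aryl sulfate should lose its alkyl group by intramolecular O-alkylation to oxirane, which is the known ethylene glycol/Cs2CO3 conversion of aryl fluorosulfates into aryl sulfates; the anionic 3'-sulfate monoester is not electrophilic and the flavone ring tolerates carbonate at room temperature.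

**Compound list**
1 | 2,4,6-trihydroxyacetophenone | CC(=O)c1c(O)cc(O)cc1O | starting material
2 | 3,4-dimethoxybenzoyl chloride | COc1ccc(C(=O)Cl)cc1OC | starting material
3 | 1-(3,4-dimethoxyphenyl)-3-(2,4,6-trihydroxyphenyl)propane-1,3-dione (drawn as the open diketone) | COc1ccc(C(=O)CC(=O)c2c(O)cc(O)cc2O)cc1OC | intermediate
4 | 5,7-dihydroxy-3',4'-dimethoxyflavone | COc1ccc(-c2cc(=O)c3c(O)cc(O)cc3o2)cc1OC | intermediate (not isolated)
5 | luteolin (5,7,3',4'-tetrahydroxyflavone) | O=c1cc(-c2ccc(O)c(O)c2)oc2cc(O)cc(O)c12 | intermediate
6 | sulfuryl fluoride | O=S(=O)(F)F | starting material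
7 | luteolin 7,4'-bis(fluorosulfate) | O=c1cc(-c2ccc(OS(=O)(=O)F)c(O)c2)oc2cc(OS(=O)(=O)F)cc(O)c12 | intermediate (not isolated)
8 | luteolin 3',4'-cyclic sulfate 7-fluorosulfate [2-(2,2-dioxido-1,3,2-benzodioxathiol-5-yl)-5-hydroxy-4-oxo-4H-chromen-7-yl fluorosulfate] | O=c1cc(-c2ccc3OS(=O)(=O)Oc3c2)oc2cc(OS(=O)(=O)F)cc(O)c12 | intermediate
9 | luteolin 3'-(hydrogen sulfate) 7-fluorosulfate | O=c1cc(-c2ccc(O)c(OS(=O)(=O)O)c2)oc2cc(OS(=O)(=O)F)cc(O)c12 | intermediate
10 | luteolin 3'-(hydrogen sulfate) 7-(2-hydroxyethyl sulfate) | O=c1cc(-c2ccc(O)c(OS(=O)(=O)O)c2)oc2cc(OS(=O)(=O)OCCO)cc(O)c12 | intermediate (not isolated)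
11 | luteolin 7,3'-disulfate | O=c1cc(-c2ccc(O)c(OS(=O)(=O)O)c2)oc2cc(OS(=O)(=O)O)cc(O)c12 | target

**Total step count:** 5. **Longest linear sequence:** 5 steps (1 → 3 → 5 → 8 → 9 → 11).

**Steps most likely to fail**

Step 4. Regiocontrol may be lost in the ring opening, with O3' departing instead of O4', or hydroxide may attack the 7-fluorosulfate at the same time. The fallback uses known chemistry only, sets out from acetophenone 1 and comes back to the route at target 11; it blocks O4' by construction.
- Purchased 4-(benzyloxy)-3-hydroxybenzoic acid F1 is bis-silylated (TBSCl, imidazole, DMF) to tert-butyldimethylsilyl 4-(benzyloxy)-3-(tert-butyldimethylsilyloxy)benzoate F2.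
- Oxalyl chloride with catalytic DMF converts the silyl ester into 4-(benzyloxy)-3-(tert-butyldimethylsilyloxy)benzoyl chloride F3.
- F3 aroylates the LiHMDS polyanion of 1 as in step 1, giving 1-[4-(benzyloxy)-3-(tert-butyldimethylsilyloxy)phenyl]-3-(2,4,6-trihydroxyphenyl)propane-1,3-dione F4.
- H2SO4 (cat.) in AcOH at 95 °C cyclodehydrates F4 and removes the silyl ether, giving 4'-O-benzylluteolin F5.
- SO3·pyridine in pyridine/DMF sulfates O7 and O3', the chelated 5-OH being unreactive, to give 4'-O-benzylluteolin 7,3'-disulfate F6.
- Hydrogenolysis (H2, Pd/C, aq. MeOH, sodium salt) removes the benzyl ether and delivers 11.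

Step 3. Sulfurylation may run on to the chelated O5, a phenoxide may attack an already formed cyclic sulfate of another molecule (oligomeric diaryl sulfates), or the cyclic sulfate may be opened during work-up. The fallback separates the O7 event from the ring-B closure; it sets out from luteolin 5 and comes back at 8.
- Ac2O/pyridine gives luteolin tetraacetate F7.
- PhSH/imidazole in NMP at 0 °C, the 7-selective deacylation of flavone peracetates, gives 5,3',4'-tri-O-acetylluteolin F8.
- SO2F2/Et3N converts the single free phenol into 5,3',4'-tri-O-acetylluteolin 7-fluorosulfate F9.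
- HCl in MeOH removes the three acetates, the fluorosulfate being acid-stable, to give luteolin 7-fluorosulfate F10.
- One equivalent of SO2F2 with iPr2NEt then closes only the ring-B cyclic sulfate, giving 8.

Step 5. The 2-hydroxyethyl group of the intermediate diester may be transferred to the free O4' phenoxide, or S–OAr fission at the activated C7 position may return a free 7-OH. The fallback unmasks the sulfate by rearrangement instead of alkyl transfer; it sets out from 9 and comes back at 11. The anion of benzohydroxamic acid (K2CO3, aq. MeCN, rt) displaces fluoride to give luteolin 3'-sulfate 7-(benzamidooxysulfonate) F11. After N-deprotonation this undergoes Lossen rearrangement, releasing the 7-sulfate monoester directly together with phenyl isocyanate, which is hydrolysed to aniline and CO2 in the medium; no alkylating intermediate is involved.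

**Further compounds**
F1 | step 4 | 4-(benzyloxy)-3-hydroxybenzoic acid (bought in) | OC(=O)c1ccc(OCc2ccccc2)c(O)c1
F2 | step 4 | tert-butyldimethylsilyl 4-(benzyloxy)-3-(tert-butyldimethylsilyloxy)benzoate | CC(C)(C)[Si](C)(C)OC(=O)c1ccc(OCc2ccccc2)c(O[Si](C)(C)C(C)(C)C)c1
F3 | step 4 | 4-(benzyloxy)-3-(tert-butyldimethylsilyloxy)benzoyl chloride | O=C(Cl)c1ccc(OCc2ccccc2)c(O[Si](C)(C)C(C)(C)C)c1
F4 | step 4 | 1-[4-(benzyloxy)-3-(tert-butyldimethylsilyloxy)phenyl]-3-(2,4,6-trihydroxyphenyl)propane-1,3-dione | O=C(CC(=O)c1c(O)cc(O)cc1O)c1ccc(OCc2ccccc2)c(O[Si](C)(C)C(C)(C)C)c1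
F5 | step 4 | 4'-O-benzylluteolin | O=c1cc(-c2ccc(OCc3ccccc3)c(O)c2)oc2cc(O)cc(O)c12
F6 | step 4 | 4'-O-benzylluteolin 7,3'-disulfate | O=c1cc(-c2ccc(OCc3ccccc3)c(OS(=O)(=O)O)c2)oc2cc(OS(=O)(=O)O)cc(O)c12
F7 | step 3 | luteolin tetraacetate | O=c1cc(-c2ccc(OC(C)=O)c(OC(C)=O)c2)oc2cc(OC(C)=O)cc(OC(C)=O)c12
F8 | step 3 | 5,3',4'-tri-O-acetylluteolin | O=c1cc(-c2ccc(OC(C)=O)c(OC(C)=O)c2)oc2cc(O)cc(OC(C)=O)c12
F9 | step 3 | 5,3',4'-tri-O-acetylluteolin 7-fluorosulfate | O=c1cc(-c2ccc(OC(C)=O)c(OC(C)=O)c2)oc2cc(OS(=O)(=O)F)cc(OC(C)=O)c12
F10 | step 3 | luteolin 7-fluorosulfate | O=c1cc(-c2ccc(O)c(O)c2)oc2cc(OS(=O)(=O)F)cc(O)c12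
F11 | step 5 | luteolin 3'-sulfate 7-(benzamidooxysulfonate) | O=c1cc(-c2ccc(O)c(OS(=O)(=O)O)c2)oc2cc(OS(=O)(=O)ONC(=O)c3ccccc3)cc(O)c12
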